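The target is cut at the bridging CH2 into two benzophenones that differ in one O-methyl group, and both come from one annulation product. Rings B and D (the 2,4-dioxygenated 6-methylphenyl rings) have the ketone-bearing C1 between C6–CH3 and C2–O, with a second oxygen on C4: the pattern of a 4-acyl-5-methylcyclohexane-1,3-dione. A Michael–Dieckmann annulation of a 1-arylbutane-1,3-dione, whose ring A carries two ortho MOM ethers, with methyl crotonate forms bonds C1–C6 and C3–C4 and closes this ring in one operation. Dehydrogenation, benzyl protection of rings B and D, release of the phloroglucinol rings and a Mannich-base coupling finish the synthesis.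

Key step: step 3

Ring labels: rings A and C are the two methylene-bridged 2,6-dihydroxy-4-methoxyphenyl rings, ring B is 2,4-dihydroxy-6-methylphenyl (on the ketone of ring A), and ring D is 4-hydroxy-2-methoxy-6-methylphenyl (on the ketone of ring C).

Assumption: 1-(2,6-dihydroxy-4-methoxyphenyl)ethan-1-one and N,N-dimethylmethyleneiminium iodide are bought. The target has no stereocentre, and the two centres of trione 7 (drawn as the trans triketone, although it is largely enolised) are transient.

Design remarks:
- Ring A is carried as its bis(methoxymethyl) ether, not as benzyl ethers. After aromatisation, rings B and D can then be benzylated and rings A and C freed alone, which confines aminomethylation and bridging to the phloroglucinol rings.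
- The 2-methoxy group of ring D is set by benzylating O4 first, because direct methylation would go to O4.

Step 1
Reactants: 1 1-(2,6-dihydroxy-4-methoxyphenyl)ethan-1-one
Product: 2 1-[4-methoxy-2,6-bis(methoxymethoxy)phenyl]ethan-1-one
Conditions: NaH (2.2 equiv), DMF, 0 °C; MOMCl (2.5 equiv), 0 °C to rt
Reagents that add atoms: chloromethyl methyl ether (MOMCl), COCCl
Why: Williamson-type O-alkylation of the two chelated phenoxides, fully formed with NaH, by the hard electrophile MOMCl masks both ortho hydroxyls, which would otherwise close a chromone ring onto the 1,3-diketone made in step 2.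

Step 2
Reactants: 2 1-[4-methoxy-2,6-bis(methoxymethoxy)phenyl]ethan-1-one; 3 ethyl acetate
Product: 4 1-[4-methoxy-2,6-bis(methoxymethoxy)phenyl]butane-1,3-dione
Conditions: NaH (3 equiv), EtOAc (6 equiv), THF, 65 °C; then AcOH, H2O, 0 °C
Reagents that add atoms: none
Why: Crossed Claisen condensation: the methyl ketone of 2 has the only enolisable position, its sodium enolate is acylated by ethyl acetate, and deprotonation of the resulting 1,3-diketone by ethoxide drives the equilibrium.

Step 3
Reactants: 4 1-[4-methoxy-2,6-bis(methoxymethoxy)phenyl]butane-1,3-dione; 5 methyl (E)-but-2-enoate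
Product: 7 trans-4-[4-methoxy-2,6-bis(methoxymethoxy)benzoyl]-5-methylcyclohexane-1,3-dione (racemic), via Michael adduct 6 (not isolated)
Conditions: NaOMe (2.0 equiv), 5 (1.5 equiv), MeOH, reflux; then AcOH to pH 4–5, 0 °C
Reagents that add atoms: none
Why: NaOMe deprotonates 4 at its central carbon, the most acidic site, and this diketonate adds to the β-carbon of 5 (Michael addition, ring B bond C1–C6) to give keto ester 6 after proton transfer. Equilibrium deprotonation of the acetyl methyl then lets that enolate attack the ester carbonyl in a 6-exo-trig Dieckmann-type Claisen closure (bond C3–C4) with loss of methoxide, and the sequence is pulled forward by formation of the delocalised trione enolate. It is the diketone variant of the Michael–Claisen annulation by which acetoacetates and crotonates give 5-methylcyclohexane-1,3-diones. The two sp3 centres C4 and C5 form without control and should settle to trans through enolisation at C4 (thermodynamic control), and both are erased in step 4. The step needs C-alkylation at the central carbon and closure from the acetyl methyl: the acidity of the 1,3-diketone secures the first, and the second follows because the aroyl group has no α-hydrogen on its aryl side and any other closure would be four-membered, while the two ortho methoxymethoxy groups shield the aryl ketone from methoxide.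

Step 4
Reactants: 7 trans-4-[4-methoxy-2,6-bis(methoxymethoxy)benzoyl]-5-methylcyclohexane-1,3-dione
Product: 8 (2,4-dihydroxy-6-methylphenyl)[4-methoxy-2,6-bis(methoxymethoxy)phenyl]methanone
Conditions: DDQ (1.1 equiv), 1,4-dioxane, 80 °C
Reagents that add atoms: none
Why: Dehydrogenative aromatisation of an acylcyclohexane-1,3-dione with a quinone: DDQ takes a hydride from C5–H of the enolised trione, loss of a C6 proton and tautomerisation give the acylresorcinol ring with aromaticity as driving force, and ring A offers DDQ neither a free phenol nor an activated benzylic ether.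

Step 5
Reactants: 8 (2,4-dihydroxy-6-methylphenyl)[4-methoxy-2,6-bis(methoxymethoxy)phenyl]methanone
Product: 9 [2,4-bis(benzyloxy)-6-methylphenyl][4-methoxy-2,6-bis(methoxymethoxy)phenyl]methanone
Conditions: BnBr (2.5 equiv), K2CO3 (3 equiv), DMF, 60 °C
Reagents that add atoms: benzyl bromide, BrCc1ccccc1
Why: Williamson ether synthesis with excess benzyl bromide in DMF alkylates the free 4-hydroxyl and, on warming, the chelated 2-hydroxyl of ring B, while the MOM acetals are stable to base.

Step 6
Reactants: 9 [2,4-bis(benzyloxy)-6-methylphenyl][4-methoxy-2,6-bis(methoxymethoxy)phenyl]methanone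
Product: 10 [2,4-bis(benzyloxy)-6-methylphenyl](2,6-dihydroxy-4-methoxyphenyl)methanone
Conditions: HCl (3 M, MeOH), THF, 40 °C
Reagents that add atoms: none
Why: Acid-catalysed acetal solvolysis in methanol removes both MOM groups as dimethoxymethane, benzyl and methyl aryl ethers being inert to dilute HCl, and frees the two phenols of ring A that the coupling needs.

Step 7
Reactants: 8 (2,4-dihydroxy-6-methylphenyl)[4-methoxy-2,6-bis(methoxymethoxy)phenyl]methanone
Product: 11 [4-(benzyloxy)-2-hydroxy-6-methylphenyl][4-methoxy-2,6-bis(methoxymethoxy)phenyl]methanone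
Conditions: BnBr (1.05 equiv), K2CO3 (1.1 equiv), acetone, 50 °C
Reagents that add atoms: benzyl bromide, BrCc1ccccc1
Why: Regioselective Williamson mono-alkylation: the 4-hydroxyl para to the carbonyl is the more acidic and unhindered phenol, whereas the 2-hydroxyl is hydrogen-bonded to the ketone and flanked by it, so one equivalent of benzyl bromide with K2CO3 in acetone should stop at the 4-benzyl ether (any dibenzyl ether formed is 9 and stays useful).

Step 8
Reactants: 11 [4-(benzyloxy)-2-hydroxy-6-methylphenyl][4-methoxy-2,6-bis(methoxymethoxy)phenyl]methanone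
Product: 12 [4-(benzyloxy)-2-methoxy-6-methylphenyl][4-methoxy-2,6-bis(methoxymethoxy)phenyl]methanone
Conditions: MeI (3 equiv), K2CO3 (3 equiv), DMF, 45 °C
Reagents that add atoms: iodomethane, CI
Why: Williamson methylation of the remaining chelated 2-hydroxyl under more forcing conditions (excess MeI, DMF) places the methyl ether of ring D at the oxygen that direct methylation of 8 would have left untouched.

Step 9
Reactants: 12 [4-(benzyloxy)-2-methoxy-6-methylphenyl][4-methoxy-2,6-bis(methoxymethoxy)phenyl]methanone
Product: 13 [4-(benzyloxy)-2-methoxy-6-methylphenyl](2,6-dihydroxy-4-methoxyphenyl)methanone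
Conditions: HCl (3 M, MeOH), THF, 40 °C
Reagents that add atoms: none
Why: Acid-catalysed acetal solvolysis as in step 6 frees the two phenols of ring C, while the benzyl ether and both methyl ethers are stable to dilute methanolic HCl.

Step 10
Reactants: 10 [2,4-bis(benzyloxy)-6-methylphenyl](2,6-dihydroxy-4-methoxyphenyl)methanone; 14 N,N-dimethylmethyleneiminium iodide
Product: 15 [2,4-bis(benzyloxy)-6-methylphenyl]{3-[(dimethylamino)methyl]-2,6-dihydroxy-4-methoxyphenyl}methanone
Conditions: 14 (1.0 equiv), CH2Cl2, 0 °C to rt; then aq NaHCO3
Reagents that add atoms: none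
Why: Mannich aminomethylation with the preformed iminium salt is an electrophilic substitution ortho to a free phenol, which only ring A offers now that ring B is fully etherified, its two open positions are equivalent, and one equivalent of reagent together with the deactivating ammonium group of the first-formed salt holds the reaction at the mono-adduct.

Step 11
Reactants: 15 [2,4-bis(benzyloxy)-6-methylphenyl]{3-[(dimethylamino)methyl]-2,6-dihydroxy-4-methoxyphenyl}methanone; 13 [4-(benzyloxy)-2-methoxy-6-methylphenyl](2,6-dihydroxy-4-methoxyphenyl)methanone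
Product: 17 {3-[(3-{[4-(benzyloxy)-2-methoxy-6-methylphenyl]carbonyl}-2,4-dihydroxy-6-methoxyphenyl)methyl]-2,6-dihydroxy-4-methoxyphenyl}[2,4-bis(benzyloxy)-6-methylphenyl]methanone, via ortho-quinone methide 16 (not isolated)
Conditions: 13 (2.0 equiv), 1,4-dioxane, 100 °C, 15 added slowly, N2 stream
Reagents that add atoms: none
Why: Thermal loss of dimethylamine from the phenolic Mannich base gives ortho-quinone methide 16, which the phloroglucinol ring C of 13 attacks through carbon at one of its two equivalent open positions (conjugate addition, then rearomatisation), the established Mannich-base route to unsymmetrical methylene-bridged acylphloroglucinols, while excess 13 and slow addition of 15 hold back double alkylation.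

Step 12
Reactants: 17 {3-[(3-{[4-(benzyloxy)-2-methoxy-6-methylphenyl]carbonyl}-2,4-dihydroxy-6-methoxyphenyl)methyl]-2,6-dihydroxy-4-methoxyphenyl}[2,4-bis(benzyloxy)-6-methylphenyl]methanone
Product: 18 {3-[(3-{[4-hydroxy-2-methoxy-6-methylphenyl]carbonyl}-2,4-dihydroxy-6-methoxyphenyl)methyl]-2,6-dihydroxy-4-methoxyphenyl}(2,4-dihydroxy-6-methylphenyl)methanone (CNP0596095.0)
Conditions: H2 (1 atm), 10% Pd/C, EtOAc–MeOH, rt
Reagents that add atoms: none
Why: Hydrogenolysis of the three aryl benzyl ethers over Pd/C at room temperature leaves the diarylmethane bridge, the aryl methyl ethers and the chelated, di-ortho-substituted benzophenone carbonyls untouched and ends the route under neutral conditions.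

Compound list
1 | 1-(2,6-dihydroxy-4-methoxyphenyl)ethan-1-one | CC(=O)c1c(O)cc(OC)cc1O | starting material
2 | 1-[4-methoxy-2,6-bis(methoxymethoxy)phenyl]ethan-1-one | CC(=O)c1c(OCOC)cc(OC)cc1OCOC | intermediate
3 | ethyl acetate | CCOC(C)=O | starting material
4 | 1-[4-methoxy-2,6-bis(methoxymethoxy)phenyl]butane-1,3-dione | COCOc1cc(OC)cc(OCOC)c1C(=O)CC(C)=O | intermediate
5 | methyl (E)-but-2-enoate (methyl crotonate) | C/C=C/C(=O)OC | starting material
6 | methyl 4-acetyl-5-[4-methoxy-2,6-bis(methoxymethoxy)phenyl]-3-methyl-5-oxopentanoate (Michael adduct, diastereomer mixture, not isolated) | COCOc1cc(OC)cc(OCOC)c1C(=O)C(C(C)=O)C(C)CC(=O)OC | intermediate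
7 | trans-4-[4-methoxy-2,6-bis(methoxymethoxy)benzoyl]-5-methylcyclohexane-1,3-dione (racemic, one enantiomer drawn; largely enolised) | COCOc1cc(OC)cc(OCOC)c1C(=O)[C@@H]1[C@@H](C)CC(=O)CC1=O | intermediate
8 | (2,4-dihydroxy-6-methylphenyl)[4-methoxy-2,6-bis(methoxymethoxy)phenyl]methanone | COCOc1cc(OC)cc(OCOC)c1C(=O)c1c(C)cc(O)cc1O | intermediate
9 | [2,4-bis(benzyloxy)-6-methylphenyl][4-methoxy-2,6-bis(methoxymethoxy)phenyl]methanone | COCOc1cc(OC)cc(OCOC)c1C(=O)c1c(C)cc(OCc2ccccc2)cc1OCc1ccccc1 | intermediate
10 | [2,4-bis(benzyloxy)-6-methylphenyl](2,6-dihydroxy-4-methoxyphenyl)methanone | COc1cc(O)c(C(=O)c2c(C)cc(OCc3ccccc3)cc2OCc2ccccc2)c(O)c1 | intermediate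
11 | [4-(benzyloxy)-2-hydroxy-6-methylphenyl][4-methoxy-2,6-bis(methoxymethoxy)phenyl]methanone | COCOc1cc(OC)cc(OCOC)c1C(=O)c1c(C)cc(OCc2ccccc2)cc1O | intermediate
12 | [4-(benzyloxy)-2-methoxy-6-methylphenyl][4-methoxy-2,6-bis(methoxymethoxy)phenyl]methanone | COCOc1cc(OC)cc(OCOC)c1C(=O)c1c(C)cc(OCc2ccccc2)cc1OC | intermediate
13 | [4-(benzyloxy)-2-methoxy-6-methylphenyl](2,6-dihydroxy-4-methoxyphenyl)methanone | COc1cc(O)c(C(=O)c2c(C)cc(OCc3ccccc3)cc2OC)c(O)c1 | intermediate
14 | N,N-dimethylmethyleneiminium iodide | C=[N+](C)C.[I-] | starting material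
15 | [2,4-bis(benzyloxy)-6-methylphenyl]{3-[(dimethylamino)methyl]-2,6-dihydroxy-4-methoxyphenyl}methanone | COc1cc(O)c(C(=O)c2c(C)cc(OCc3ccccc3)cc2OCc2ccccc2)c(O)c1CN(C)C | intermediate
16 | 2-[2,4-bis(benzyloxy)-6-methylbenzoyl]-3-hydroxy-5-methoxy-6-methylidenecyclohexa-2,4-dien-1-one (ortho-quinone methide, not isolated) | C=C1C(OC)=CC(O)=C(C(=O)c2c(C)cc(OCc3ccccc3)cc2OCc2ccccc2)C1=O | intermediate
17 | {3-[(3-{[4-(benzyloxy)-2-methoxy-6-methylphenyl]carbonyl}-2,4-dihydroxy-6-methoxyphenyl)methyl]-2,6-dihydroxy-4-methoxyphenyl}[2,4-bis(benzyloxy)-6-methylphenyl]methanone | COc1cc(O)c(C(=O)c2c(C)cc(OCc3ccccc3)cc2OCc2ccccc2)c(O)c1Cc1c(OC)cc(O)c(C(=O)c2c(C)cc(OCc3ccccc3)cc2OC)c1O | intermediate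
18 | {3-[(3-{[4-hydroxy-2-methoxy-6-methylphenyl]carbonyl}-2,4-dihydroxy-6-methoxyphenyl)methyl]-2,6-dihydroxy-4-methoxyphenyl}(2,4-dihydroxy-6-methylphenyl)methanone (CNP0596095.0) | COc1cc(O)c(C(=O)c2c(C)cc(O)cc2O)c(O)c1Cc1c(OC)cc(O)c(C(=O)c2c(C)cc(O)cc2OC)c1O | target

Total step count: 12.
Longest linear sequence: 9 steps (steps 1, 2, 3, 4, 5, 6, 10, 11, 12; the branch through steps 7, 8, 9 is equally long).

Steps most likely to fail

1. Step 3 (key step). The conjugate addition of the hindered diketonate to the weakly electrophilic β-methyl acrylate may be slow and reversible, and methoxide may drain material by retro-Claisen loss of the acetyl group before ring closure. Fallback, setting out from 4 and coming back at 7: the crotonate is replaced by the doubly activated diethyl ethylidenemalonate (NaOEt, EtOH, reflux). Conjugate addition should then be easy and give diethyl 2-{3-acetyl-4-[4-methoxy-2,6-bis(methoxymethoxy)phenyl]-4-oxobutan-2-yl}propanedioate F1, which closes by the same attack of the acetyl methyl on one ester group to ethyl 3-[4-methoxy-2,6-bis(methoxymethoxy)benzoyl]-2-methyl-4,6-dioxocyclohexane-1-carboxylate F2. Saponification with aqueous NaOH, acidification to pH 4 and gentle warming (the hydrolysis–decarboxylation sequence used for dimedone) should then deliver 7.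

2. Step 4. Hydride abstraction may be outrun by addition of the quinone to the enolised C2 position of the dione, or the oxidation may stall. Fallback, setting out from 7 and coming back at 8: palladium-catalysed aerobic dehydrogenation (Pd(O2CCF3)2, 2-(dimethylamino)pyridine, DMSO, O2 at 1 atm, 80 °C), in which a divalent palladium enolate undergoes β-hydride elimination and O2 reoxidises the metal. This option exists because ring A carries acetals and no benzyl ether at this stage. It makes no compound outside the list (F0).

3. Step 11. At 100 °C the quinone methide may alkylate the remaining open position of ring A or ring C of the product, condense with its own precursor, or pass its methylene group to 13 by amine exchange, which would give symmetrical dimers. Fallback, setting out from 15 and coming back at 17: 15 is quaternised with MeI (THF, rt) to 1-[3-(2,4-bis(benzyloxy)-6-methylbenzoyl)-2,4-dihydroxy-6-methoxyphenyl]-N,N,N-trimethylmethanaminium iodide F3. Treated with 13 and NaHCO3 in aqueous MeCN at 0 °C to rt, F3 should release quinone methide 16 by loss of trimethylamine at low temperature, where methylene transfer is slow, and 13 should trap it to give 17.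

Further compounds
F1 | step 3 | diethyl 2-{3-acetyl-4-[4-methoxy-2,6-bis(methoxymethoxy)phenyl]-4-oxobutan-2-yl}propanedioate (diastereomer mixture) | CCOC(=O)C(C(=O)OCC)C(C)C(C(C)=O)C(=O)c1c(OCOC)cc(OC)cc1OCOC
F2 | step 3 | ethyl 3-[4-methoxy-2,6-bis(methoxymethoxy)benzoyl]-2-methyl-4,6-dioxocyclohexane-1-carboxylate (diastereomer mixture) | CCOC(=O)C1C(C)C(C(=O)c2c(OCOC)cc(OC)cc2OCOC)C(=O)CC1=O
F0 | step 4 | none | none
F3 | step 11 | 1-[3-(2,4-bis(benzyloxy)-6-methylbenzoyl)-2,4-dihydroxy-6-methoxyphenyl]-N,N,N-trimethylmethanaminium iodide | COc1cc(O)c(C(=O)c2c(C)cc(OCc3ccccc3)cc2OCc2ccccc2)c(O)c1C[N+](C)(C)C.[I-]
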